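## Retrosynthetic overview

1. Floranol is reached from its tris-MOM ether; global acetal cleavage is the last step.
2. The C ring (C2–C3 bond, both stereocentres) comes from an enantioconvergent ring contraction: a stepwise 1,2 O→C shift of a racemic seven-membered aryl benzylidene acetal (a 1,3-benzodioxepin-5-one).
3. That acetal comes from an A-ring 2-hydroxyaryl hydroxymethyl ketone and 2-(methoxymethoxy)benzaldehyde (B ring, from phenol by MOM protection and ortho-formylation).
4. The A-ring ketone comes from resorcinol: bis-MOM ether, C2 hydroxylation and methylation, Ir C–H borylation/oxidation at C5, O-silylation, then two ortho-lithiations (prenyl bromide; acetoxyacetyl chloride).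
5. Ring order: rings A and B are bought as benzenes; the seven-membered dioxepinone is closed first and then contracted to the six-membered pyranone C ring.

Assumption: the sense of induction of the new step 12 cannot be predicted; the route is written for the enantiomer of the acid that favours the (2R,3R) series.

## Route

Step 1
Reactants: 1 resorcinol
Product: 2 1,3-bis(methoxymethoxy)benzene
Conditions: MOMCl (2.4 equiv), NaH (2.4 equiv), DMF, 0 °C → rt
Reagents that add atoms: chloromethyl methyl ether (MOMCl), COCCl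
Why: Williamson O-alkylation of the bis-phenoxide (MOM protection); the two OMOM groups later direct all lithiations and mark the future 5-OH and 7-OH.

Step 2
Reactants: 2 1,3-bis(methoxymethoxy)benzene
Product: 5 2,6-bis(methoxymethoxy)phenol, via 2-lithio-1,3-bis(methoxymethoxy)benzene 3 (not isolated), via dimethyl arylboronate 4 (not isolated)
Conditions: n-BuLi, THF, 0 °C; B(OMe)3, −78 °C → rt; then AcOH, 30 % H2O2, 0 °C → rt
Reagents that add atoms: hydrogen peroxide, OO
Why: Directed ortho-metalation occurs at C2 between the two cooperating OMOM groups, and borylation followed by oxidative C–B to C–O conversion gives the phenol.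

Step 3
Reactants: 5 2,6-bis(methoxymethoxy)phenol
Product: 6 2-methoxy-1,3-bis(methoxymethoxy)benzene
Conditions: MeI, K2CO3, acetone, reflux
Reagents that add atoms: iodomethane, CI
Why: Williamson O-methylation installs the future 6-OMe between the two MOM ethers.

Step 4
Reactants: 6 2-methoxy-1,3-bis(methoxymethoxy)benzene
Product: 8 4-methoxy-3,5-bis(methoxymethoxy)phenol, via aryl pinacol boronate 7 (not isolated)
Conditions: [Ir(cod)OMe]2 (1.5 mol %), dtbpy (3 mol %), B2pin2 (0.55 equiv), THF, 80 °C; then 30 % H2O2, NaOH (cat.), 0 °C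
Reagents that add atoms: hydrogen peroxide, OO
Why: Iridium-catalysed C–H borylation is sterically controlled and takes the only C–H without an ortho substituent (C5), and the boronate is oxidised in the same flask to the phenol (C–H borylation/oxidation).

Step 5
Reactants: 8 4-methoxy-3,5-bis(methoxymethoxy)phenol
Product: 9 triisopropyl[4-methoxy-3,5-bis(methoxymethoxy)phenoxy]silane
Conditions: TIPSCl, imidazole, DMF, rt
Reagents that add atoms: chlorotriisopropylsilane (TIPSCl), CC(C)[Si](Cl)(C(C)C)C(C)C
Why: O-silylation keeps the future ring oxygen O1 distinct from the two MOM-protected oxygens, and the bulky TIPS group resists anionic O→C silyl migration in the next two lithiations.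

Step 6
Reactants: 9 triisopropyl[4-methoxy-3,5-bis(methoxymethoxy)phenoxy]silane; 10 prenyl bromide (1-bromo-3-methylbut-2-ene)
Product: 12 triisopropyl[4-methoxy-3,5-bis(methoxymethoxy)-2-(3-methylbut-2-en-1-yl)phenoxy]silane, via aryllithium 11 (not isolated)
Conditions: n-BuLi (1.1 equiv), THF, 0 °C; CuI (10 mol %), then 10, −78 °C → rt
Reagents that add atoms: none
Why: Directed ortho-metalation at one of the two equivalent ring C–H (each between OMOM and OTIPS) and copper-catalysed SN2 allylation of the aryllithium give the linear prenyl group.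

Step 7
Reactants: 12 triisopropyl[4-methoxy-3,5-bis(methoxymethoxy)-2-(3-methylbut-2-en-1-yl)phenoxy]silane; 13 acetoxyacetyl chloride
Product: 16 2-{3-methoxy-2,4-bis(methoxymethoxy)-5-(3-methylbut-2-en-1-yl)-6-[(triisopropylsilyl)oxy]phenyl}-2-oxoethyl acetate, via aryllithium 14 (not isolated), via arylzinc chloride 15 (not isolated)
Conditions: n-BuLi (1.1 equiv), THF, 0 °C; ZnCl2, −78 → 0 °C; 13, Pd(PPh3)4 (5 mol %), 0 °C → rt
Reagents that add atoms: none
Why: A second directed ortho-metalation at the last ring C–H, transmetalation to zinc and Pd-catalysed Negishi acylation give the aryl ketone without over-addition or enolisation.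

Step 8
Reactants: 16 2-{3-methoxy-2,4-bis(methoxymethoxy)-5-(3-methylbut-2-en-1-yl)-6-[(triisopropylsilyl)oxy]phenyl}-2-oxoethyl acetate
Product: 17 2-hydroxy-1-[2-hydroxy-5-methoxy-4,6-bis(methoxymethoxy)-3-(3-methylbut-2-en-1-yl)phenyl]ethan-1-one
Conditions: K2CO3 (0.5 equiv), MeOH, 40 °C, argon
Reagents that add atoms: none
Why: Methanolysis (Zemplén-type transesterification) removes the acetate and the aryl silyl ether, which is base-labile because its phenoxide is ortho-acyl stabilised; the MOM ethers stay, so only O1–H and the primary OH are free.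

Step 9
Reactants: 18 phenol
Product: 19 (methoxymethoxy)benzene
Conditions: MOMCl, NaH, DMF, 0 °C → rt
Reagents that add atoms: chloromethyl methyl ether (MOMCl), COCCl
Why: Williamson O-alkylation (MOM protection) installs the directing group for the ortho-formylation and the protecting group for the 2'-OH.

Step 10
Reactants: 19 (methoxymethoxy)benzene
Product: 22 2-(methoxymethoxy)benzaldehyde, via 2-(methoxymethoxy)phenyllithium 20 (not isolated), via lithium hemiaminal alkoxide 21 (not isolated)
Conditions: n-BuLi, TMEDA, Et2O, 0 °C → rt; DMF, −78 °C → rt; H2O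
Reagents that add atoms: N,N-dimethylformamide, CN(C)C=O
Why: Directed ortho-metalation next to OMOM followed by formylation with DMF (Bouveault-type) gives the ortho-aldehyde only.

Step 11
Reactants: 17 2-hydroxy-1-[2-hydroxy-5-methoxy-4,6-bis(methoxymethoxy)-3-(3-methylbut-2-en-1-yl)phenyl]ethan-1-one; 22 2-(methoxymethoxy)benzaldehyde
Product: 23 rac-7-methoxy-6,8-bis(methoxymethoxy)-2-[2-(methoxymethoxy)phenyl]-9-(3-methylbut-2-en-1-yl)-2H-1,3-benzodioxepin-5(4H)-one
Conditions: PPTS (10 mol %), PhMe, 90 °C, 4 Å MS (Soxhlet)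
Reagents that add atoms: none
Why: Acid-catalysed dehydrative acetalisation; only O1–H and the primary OH are free, so the seven-membered dioxepinone is the only cyclic acetal possible, and its acetal stereocentre (racemic) is erased in step 12.

Step 12
Reactants: 23 rac-7-methoxy-6,8-bis(methoxymethoxy)-2-[2-(methoxymethoxy)phenyl]-9-(3-methylbut-2-en-1-yl)-2H-1,3-benzodioxepin-5(4H)-one
Product: 25 (2R,3R)-3-hydroxy-6-methoxy-5,7-bis(methoxymethoxy)-2-[2-(methoxymethoxy)phenyl]-8-(3-methylbut-2-en-1-yl)-2,3-dihydro-4H-1-benzopyran-4-one, via ring-opened oxocarbenium enediolate zwitterion 24 (not isolated)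
Conditions: TRIP N-triflylphosphoramide (10 mol %, enantiomer giving the drawn configuration), PhMe, 5 Å MS, −20 → 0 °C
Reagents that add atoms: none
Why: Proposed new method: a catalytic enantioselective ring-contracting 1,2 O→C shift of an O,O-acetal, in which the chiral acid protonates the alkyl acetal oxygen O3 and ionises C2–O3 to a tethered aryloxocarbenium paired with the chiral anion, the released glycolyl ketone enolises to the enediol (24), and its carbon (old C4) adds to the oxocarbenium inside the ion pair in a stepwise, non-pericyclic C–C bond formation that contracts the seven-membered ring to the pyranone; the racemic acetal centre is erased in the cation, so the anion alone fixes C2 as R, and C3 settles as R in the diequatorial 2,3-trans isomer by acid-mediated enediol equilibration while C2, now a plain benzylic ether, cannot epimerise; the closest known reaction types are the Lewis-acid Petasis–Ferrier rearrangement, its chiral-phosphoric-acid aza variant, chiral-acid additions of enols to acetal-derived oxocarbenium ions and the anionic acetal [1,2]-Wittig rearrangement.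

Step 13
Reactants: 25 (2R,3R)-3-hydroxy-6-methoxy-5,7-bis(methoxymethoxy)-2-[2-(methoxymethoxy)phenyl]-8-(3-methylbut-2-en-1-yl)-2,3-dihydro-4H-1-benzopyran-4-one
Product: 26 floranol, (2R,3R)-3,5,7-trihydroxy-2-(2-hydroxyphenyl)-6-methoxy-8-(3-methylbut-2-en-1-yl)-2,3-dihydro-4H-1-benzopyran-4-one
Conditions: 3 M HCl, MeOH, 45 °C
Reagents that add atoms: none
Why: Acid-catalysed transacetalisation removes the three MOM ethers as dimethoxymethane under conditions that spare the prenyl group; C2 and C3 are not touched and trans is also the thermodynamic isomer, so (2R,3R) is kept.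

## Compound list

1 | resorcinol (benzene-1,3-diol) | Oc1cccc(O)c1 | starting material
2 | 1,3-bis(methoxymethoxy)benzene | COCOc1cccc(OCOC)c1 | intermediate
3 | [2,6-bis(methoxymethoxy)phenyl]lithium (not isolated) | [Li]c1c(OCOC)cccc1OCOC | intermediate
4 | dimethyl [2,6-bis(methoxymethoxy)phenyl]boronate (not isolated) | COB(OC)c1c(OCOC)cccc1OCOC | intermediate
5 | 2,6-bis(methoxymethoxy)phenol | COCOc1cccc(OCOC)c1O | intermediate
6 | 2-methoxy-1,3-bis(methoxymethoxy)benzene | COCOc1cccc(OCOC)c1OC | intermediate
7 | 2-[4-methoxy-3,5-bis(methoxymethoxy)phenyl]-4,4,5,5-tetramethyl-1,3,2-dioxaborolane (not isolated) | COCOc1cc(cc(OCOC)c1OC)B1OC(C)(C)C(C)(C)O1 | intermediate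
8 | 4-methoxy-3,5-bis(methoxymethoxy)phenol | COCOc1cc(O)cc(OCOC)c1OC | intermediate
9 | triisopropyl[4-methoxy-3,5-bis(methoxymethoxy)phenoxy]silane | COCOc1cc(O[Si](C(C)C)(C(C)C)C(C)C)cc(OCOC)c1OC | intermediate
10 | prenyl bromide (1-bromo-3-methylbut-2-ene) | CC(C)=CCBr | starting material
11 | {3-methoxy-2,4-bis(methoxymethoxy)-6-[(triisopropylsilyl)oxy]phenyl}lithium (not isolated) | [Li]c1c(OCOC)c(OC)c(OCOC)cc1O[Si](C(C)C)(C(C)C)C(C)C | intermediate
12 | triisopropyl[4-methoxy-3,5-bis(methoxymethoxy)-2-(3-methylbut-2-en-1-yl)phenoxy]silane | CC(C)=CCc1c(OCOC)c(OC)c(OCOC)cc1O[Si](C(C)C)(C(C)C)C(C)C | intermediate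
13 | acetoxyacetyl chloride (2-chloro-2-oxoethyl acetate) | CC(=O)OCC(Cl)=O | starting material
14 | {3-methoxy-2,4-bis(methoxymethoxy)-5-(3-methylbut-2-en-1-yl)-6-[(triisopropylsilyl)oxy]phenyl}lithium (not isolated) | [Li]c1c(OCOC)c(OC)c(OCOC)c(CC=C(C)C)c1O[Si](C(C)C)(C(C)C)C(C)C | intermediate
15 | chloro{3-methoxy-2,4-bis(methoxymethoxy)-5-(3-methylbut-2-en-1-yl)-6-[(triisopropylsilyl)oxy]phenyl}zinc (not isolated) | Cl[Zn]c1c(OCOC)c(OC)c(OCOC)c(CC=C(C)C)c1O[Si](C(C)C)(C(C)C)C(C)C | intermediate
16 | 2-{3-methoxy-2,4-bis(methoxymethoxy)-5-(3-methylbut-2-en-1-yl)-6-[(triisopropylsilyl)oxy]phenyl}-2-oxoethyl acetate | CC(=O)OCC(=O)c1c(OCOC)c(OC)c(OCOC)c(CC=C(C)C)c1O[Si](C(C)C)(C(C)C)C(C)C | intermediate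
17 | 2-hydroxy-1-[2-hydroxy-5-methoxy-4,6-bis(methoxymethoxy)-3-(3-methylbut-2-en-1-yl)phenyl]ethan-1-one | OCC(=O)c1c(OCOC)c(OC)c(OCOC)c(CC=C(C)C)c1O | intermediate
18 | phenol | Oc1ccccc1 | starting material
19 | (methoxymethoxy)benzene | COCOc1ccccc1 | intermediate
20 | [2-(methoxymethoxy)phenyl]lithium (not isolated) | [Li]c1ccccc1OCOC | intermediate
21 | lithium (dimethylamino)[2-(methoxymethoxy)phenyl]methanolate (not isolated) | [Li]OC(N(C)C)c1ccccc1OCOC | intermediate
22 | 2-(methoxymethoxy)benzaldehyde | COCOc1ccccc1C=O | intermediate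
23 | rac-7-methoxy-6,8-bis(methoxymethoxy)-2-[2-(methoxymethoxy)phenyl]-9-(3-methylbut-2-en-1-yl)-2H-1,3-benzodioxepin-5(4H)-one (racemic at acetal carbon C2) | COCOc1c(OC)c(OCOC)c(CC=C(C)C)c2OC(OCC(=O)c12)c1ccccc1OCOC | intermediate
24 | ring-opened oxocarbenium enediolate zwitterion of 23 (not isolated; enediol geometry not defined) | COCOc1c(OC)c(OCOC)c(CC=C(C)C)c([O+]=Cc2ccccc2OCOC)c1C(O)=C[O-] | intermediate
25 | (2R,3R)-3-hydroxy-6-methoxy-5,7-bis(methoxymethoxy)-2-[2-(methoxymethoxy)phenyl]-8-(3-methylbut-2-en-1-yl)-2,3-dihydro-4H-1-benzopyran-4-one | COc1c(OCOC)c(CC=C(C)C)c2c(c1OCOC)C(=O)[C@H](O)[C@@H](c1ccccc1OCOC)O2 | intermediate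
26 | floranol, (2R,3R)-3,5,7-trihydroxy-2-(2-hydroxyphenyl)-6-methoxy-8-(3-methylbut-2-en-1-yl)-2,3-dihydro-4H-1-benzopyran-4-one | COc1c(O)c(CC=C(C)C)c2c(c1O)C(=O)[C@H](O)[C@@H](c1ccccc1O)O2 | target

## Step count and risks

Total: 13 steps. Longest linear sequence: 11 steps (steps 1–8, then 11, 12 and 13, from resorcinol).

Three steps most likely to fail:

**The ring contraction (step 12, the proposed new step).** It may fail through slow enolisation of the electron-rich aryl ketone, loss of a MOM group under the strong acid, or low enantioselectivity. The fallback uses known chemistry, sets out from 17 and 22 and comes back at 25. A dinuclear zinc–ProPhenol direct asymmetric aldol of the α-hydroxy ketone 17 with aldehyde 22 gives the syn diol (2R,3S)-2,3-dihydroxy-1-[2-hydroxy-5-methoxy-4,6-bis(methoxymethoxy)-3-(3-methylbut-2-en-1-yl)phenyl]-3-[2-(methoxymethoxy)phenyl]propan-1-one F1. An intramolecular Mitsunobu etherification (PPh3, DIAD, THF, 0 °C) then closes the phenolic oxygen onto the benzylic carbinol with inversion, which turns the syn diol into the 2,3-trans chromanone 25.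

**The seven-membered acetalisation (step 11).** The hindered, hydrogen-bonded phenol and the ring size make the equilibrium uncertain. The fallback replaces carbonyl condensation by oxidative acetalisation, sets out from 17 and 22 and comes back at 23. NaBH4 reduces 22 to [2-(methoxymethoxy)phenyl]methanol F2, and an Appel reaction (CBr4, PPh3) gives 1-(bromomethyl)-2-(methoxymethoxy)benzene F3. K2CO3 in acetone alkylates only the phenolic oxygen of 17 to give 2-hydroxy-1-[5-methoxy-4,6-bis(methoxymethoxy)-2-{[2-(methoxymethoxy)phenyl]methoxy}-3-(3-methylbut-2-en-1-yl)phenyl]ethan-1-one F4. Anhydrous DDQ (4 Å MS, CH2Cl2, 0 °C) then abstracts the benzylic hydride of this 2-alkoxybenzyl ether, and the primary hydroxyl closes onto the resulting oxocarbenium ion to give 23.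

**The second lithiation and acylation (step 7).** The di-ortho-substituted arylzinc may couple slowly, or the acid chloride may be consumed unproductively. The fallback sets out from 12 and comes back at 16. Compound 12 is lithiated as before (14) and treated directly with 2-chloro-N-methoxy-N-methylacetamide, whose stable chelated adduct gives 2-chloro-1-{3-methoxy-2,4-bis(methoxymethoxy)-5-(3-methylbut-2-en-1-yl)-6-[(triisopropylsilyl)oxy]phenyl}ethan-1-one F5 on work-up. SN2 displacement of the α-chloride with caesium acetate in DMF then gives 16.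

## Further compounds

F1 | step 12 | (2R,3S)-2,3-dihydroxy-1-[2-hydroxy-5-methoxy-4,6-bis(methoxymethoxy)-3-(3-methylbut-2-en-1-yl)phenyl]-3-[2-(methoxymethoxy)phenyl]propan-1-one | COCOc1c(OC)c(OCOC)c(CC=C(C)C)c(O)c1C(=O)[C@H](O)[C@@H](O)c1ccccc1OCOC
F2 | step 11 | [2-(methoxymethoxy)phenyl]methanol | COCOc1ccccc1CO
F3 | step 11 | 1-(bromomethyl)-2-(methoxymethoxy)benzene | COCOc1ccccc1CBr
F4 | step 11 | 2-hydroxy-1-[5-methoxy-4,6-bis(methoxymethoxy)-2-{[2-(methoxymethoxy)phenyl]methoxy}-3-(3-methylbut-2-en-1-yl)phenyl]ethan-1-one | OCC(=O)c1c(OCOC)c(OC)c(OCOC)c(CC=C(C)C)c1OCc1ccccc1OCOC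
F5 | step 7 | 2-chloro-1-{3-methoxy-2,4-bis(methoxymethoxy)-5-(3-methylbut-2-en-1-yl)-6-[(triisopropylsilyl)oxy]phenyl}ethan-1-one | ClCC(=O)c1c(OCOC)c(OC)c(OCOC)c(CC=C(C)C)c1O[Si](C(C)C)(C(C)C)C(C)C
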